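## Retrosynthetic overview

1. The target comes from oxidation of the C1 carbinol, after desilylation, cross-metathesis capping of an allyl group to the prenyl terminus, and peracid epoxidation anti to a C1 silyl ether. The oxirane is the only ring closed in the route (step 7).
2. Key disconnection C5–C7: the alkenyl radical from (S)-2-bromohexa-1,5-dien-3-ol adds intermolecularly to the diene terminus of a protected toluene cis-dihydrodiol, anti to the ring oxygens. H-atom transfer to the resulting allyl radical leaves the C2=C3 alkene.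
3. The six-membered carbocycle is never constructed: it is the dearomatised ring of toluene. Enzymatic cis-dihydroxylation fixes the C6–O stereocentre; the distal OH is then senecioylated and the proximal OH silylated.
4. Side chain: C8 is set by asymmetric allylboration of 2-bromoacrolein; the angelate is installed by Yamaguchi esterification after the coupling.

Assumption: 2-bromoacrolein (five non-hydrogen atoms, freshly distilled) is taken as purchasable. Locants used below: C1 = future ketone carbon, C2 (methyl-bearing) and C3 = future oxirane carbons, C4 = ring CH2, C5 = side-chain-bearing carbon, C6 = senecioate carbon, C7 = side-chain vinyl carbon, C8 = angelate carbon.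

## Route

Step 1
Reactants: 1 toluene
Product: 2 (1S,2R)-3-methylcyclohexa-3,5-diene-1,2-diol
Conditions: E. coli JM109(pDTG601) whole cells expressing toluene dioxygenase, air, glucose, phosphate buffer pH 6.8, 35 °C, toluene fed as vapour; EtOAc extraction
Reagents that add atoms: dioxygen, O=O
Why: Toluene dioxygenase effects an enzymatic arene cis-dihydroxylation (dearomatisation) at the 2,3-positions from one face, giving the (1S,2R)-diol in >98% ee and thereby fixing the C6–O configuration of the target (and, temporarily, C1), with NADH recycled by the cells.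

Step 2
Reactants: 2 (1S,2R)-3-methylcyclohexa-3,5-diene-1,2-diol; 3 3-methylbut-2-enoyl chloride (senecioyl chloride)
Product: 4 (1S,6R)-6-hydroxy-5-methylcyclohexa-2,4-dien-1-yl 3-methylbut-2-enoate
Conditions: 3 (1.05 equiv), pyridine, CH2Cl2, −78 → −40 °C
Reagents that add atoms: none
Why: The hydroxyl remote from the methyl group is the less hindered, pseudo-equatorial one, so low-temperature O-acylation (nucleophilic acyl substitution with a weak base that avoids vinylketene formation) is selective for the future C6 oxygen and touches no stereocentre.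

Step 3
Reactants: 4 (1S,6R)-6-hydroxy-5-methylcyclohexa-2,4-dien-1-yl 3-methylbut-2-enoate
Product: 5 (1S,6R)-6-[(tert-butyldimethylsilyl)oxy]-5-methylcyclohexa-2,4-dien-1-yl 3-methylbut-2-enoate
Conditions: TBSOTf, 2,6-lutidine, CH2Cl2, −78 °C
Reagents that add atoms: tert-butyldimethylsilyl trifluoromethanesulfonate (TBSOTf), CC(C)(C)[Si](C)(C)OS(=O)(=O)C(F)(F)F
Why: Silyl triflate O-silylation caps the remaining hindered allylic hydroxyl at −78 °C before acyl migration or aromatisation can occur, and the bulky C1 silyl ether later screens the lower ring face.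

Step 4
Reactants: 6 allylmagnesium bromide; 7 2-bromoacrolein
Product: 10 (S)-2-bromohexa-1,5-dien-3-ol, via allylborane 8 (not isolated), via borinate 9 (not isolated)
Conditions: (−)-Ipc2BOMe (the reagent made from (+)-α-pinene), 6, Et2O, 0 °C → rt; then 7, −78 °C; then NaOH, H2O2, 0 °C → rt
Reagents that add atoms: none
Why: Brown asymmetric allylboration proceeds through a chair Zimmerman–Traxler transition state in which the (+)-α-pinene-derived reagent attacks the Si face of the enal, which for this substrate corresponds to the (S)-carbinol (C8).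

Step 5
Reactants: 5 (1S,6R)-6-[(tert-butyldimethylsilyl)oxy]-5-methylcyclohexa-2,4-dien-1-yl 3-methylbut-2-enoate; 10 (S)-2-bromohexa-1,5-dien-3-ol
Product: 11 (1S,2R,6S)-2-[(tert-butyldimethylsilyl)oxy]-6-[(3S)-3-hydroxyhexa-1,5-dien-2-yl]-3-methylcyclohex-3-en-1-yl 3-methylbut-2-enoate
Conditions: 10 (2.5 equiv) and Bu3SnH (2.7 equiv) by syringe pump over 8 h, 2,2'-azobis(4-methoxy-2,4-dimethylvaleronitrile) (0.2 equiv), PhH (0.5 M in 5), 40 °C
Reagents that add atoms: none
Why: Proposed new method: Bu3Sn• abstracts bromine from 10 to give a σ-alkenyl radical that adds to the unsubstituted diene terminus C5 of 5 on the face anti to the two oxygen substituents (the pseudo-axial C1–OTBS blocks the lower face), setting C5 trans to the senecioate, and the allyl radical formed is reduced by Bu3SnH at its less hindered terminus C4 to leave the trisubstituted C2=C3 alkene; the closest known reaction type is the tin hydride-mediated reductive (Giese-type) addition of alkenyl and aryl radicals to alkenes and 1,3-dienes.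

Step 6
Reactants: 11 (1S,2R,6S)-2-[(tert-butyldimethylsilyl)oxy]-6-[(3S)-3-hydroxyhexa-1,5-dien-2-yl]-3-methylcyclohex-3-en-1-yl 3-methylbut-2-enoate; 12 angelic acid ((Z)-2-methylbut-2-enoic acid)
Product: 14 (1S,2R,6S)-2-[(tert-butyldimethylsilyl)oxy]-3-methyl-6-[(3S)-3-{[(Z)-2-methylbut-2-enoyl]oxy}hexa-1,5-dien-2-yl]cyclohex-3-en-1-yl 3-methylbut-2-enoate, via mixed anhydride 13 (not isolated)
Conditions: 12, 2,4,6-trichlorobenzoyl chloride, Et3N, PhMe, rt, 2 h; then 11, 80 °C
Reagents that add atoms: none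
Why: Yamaguchi esterification through the preformed mixed anhydride without DMAP acylates the only free hydroxyl and is the standard way to install an angelate without Z-to-E isomerisation to the tiglate; C8 is untouched.

Step 7
Reactants: 14 (1S,2R,6S)-2-[(tert-butyldimethylsilyl)oxy]-3-methyl-6-[(3S)-3-{[(Z)-2-methylbut-2-enoyl]oxy}hexa-1,5-dien-2-yl]cyclohex-3-en-1-yl 3-methylbut-2-enoate
Product: 15 (1S,2S,3S,4S,6S)-2-[(tert-butyldimethylsilyl)oxy]-1-methyl-4-[(3S)-3-{[(Z)-2-methylbut-2-enoyl]oxy}hexa-1,5-dien-2-yl]-7-oxabicyclo[4.1.0]heptan-3-yl 3-methylbut-2-enoate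
Conditions: mCPBA, NaHCO3, CH2Cl2, 0 °C
Reagents that add atoms: 3-chloroperoxybenzoic acid (mCPBA), OOC(=O)c1cccc(Cl)c1
Why: Prilezhaev epoxidation picks the only electron-rich trisubstituted alkene (the enoates, the allylic-ester-deactivated 1,1-disubstituted alkene and the vinyl group react far more slowly) and, because allylic 1,2-strain with the C2 methyl holds the C1–OTBS pseudo-axial on the lower face, delivers oxygen from the upper face to set C2 and C3 cis to the side chain and trans to both ring oxygens.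

Step 8
Reactants: 15 (1S,2S,3S,4S,6S)-2-[(tert-butyldimethylsilyl)oxy]-1-methyl-4-[(3S)-3-{[(Z)-2-methylbut-2-enoyl]oxy}hexa-1,5-dien-2-yl]-7-oxabicyclo[4.1.0]heptan-3-yl 3-methylbut-2-enoate; 16 2-methylbut-2-ene
Product: 17 (1S,2S,3S,4S,6S)-2-[(tert-butyldimethylsilyl)oxy]-1-methyl-4-[(3S)-6-methyl-3-{[(Z)-2-methylbut-2-enoyl]oxy}hepta-1,5-dien-2-yl]-7-oxabicyclo[4.1.0]heptan-3-yl 3-methylbut-2-enoate
Conditions: 16 (large excess), second-generation Grubbs catalyst RuCl2(=CHPh)(H2IMes)(PCy3) (5 mol %), CH2Cl2, 40 °C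
Reagents that add atoms: none
Why: Olefin cross-metathesis engages only the monosubstituted alkene, the 1,1-disubstituted alkene and the trisubstituted enoates being spectators for the ruthenium carbene, and excess 2-methylbut-2-ene converts it into the trisubstituted prenyl terminus with loss of propene.

Step 9
Reactants: 17 (1S,2S,3S,4S,6S)-2-[(tert-butyldimethylsilyl)oxy]-1-methyl-4-[(3S)-6-methyl-3-{[(Z)-2-methylbut-2-enoyl]oxy}hepta-1,5-dien-2-yl]-7-oxabicyclo[4.1.0]heptan-3-yl 3-methylbut-2-enoate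
Product: 18 (1R,2S,3S,4S,6S)-2-hydroxy-1-methyl-4-[(3S)-6-methyl-3-{[(Z)-2-methylbut-2-enoyl]oxy}hepta-1,5-dien-2-yl]-7-oxabicyclo[4.1.0]heptan-3-yl 3-methylbut-2-enoate
Conditions: Bu4NF, AcOH (1:1), THF, 0 °C → rt
Reagents that add atoms: none
Why: Fluoride-mediated desilylation buffered with acetic acid frees the C1 hydroxyl without generating an alkoxide, which avoids senecioyl migration from the cis C6 oxygen and Payne rearrangement of the neighbouring oxirane.

Step 10
Reactants: 18 (1R,2S,3S,4S,6S)-2-hydroxy-1-methyl-4-[(3S)-6-methyl-3-{[(Z)-2-methylbut-2-enoyl]oxy}hepta-1,5-dien-2-yl]-7-oxabicyclo[4.1.0]heptan-3-yl 3-methylbut-2-enoate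
Product: 19 (1S,3S,4S,6S)-1-methyl-4-[(3S)-6-methyl-3-{[(Z)-2-methylbut-2-enoyl]oxy}hepta-1,5-dien-2-yl]-2-oxo-7-oxabicyclo[4.1.0]heptan-3-yl 3-methylbut-2-enoate (CNP0333561.1)
Conditions: Dess–Martin periodinane, pyridine, CH2Cl2, 0 °C → rt
Reagents that add atoms: none
Why: Dess–Martin oxidation converts the secondary epoxy alcohol into the epoxy ketone under buffered, non-enolising conditions, so the C6 stereocentre (already in the more stable trans arrangement) and the oxirane survive and the target is obtained.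

## Compound list

1 | toluene | Cc1ccccc1 | starting material
2 | (1S,2R)-3-methylcyclohexa-3,5-diene-1,2-diol | O[C@H]1C=CC=C(C)[C@H]1O | intermediate
3 | 3-methylbut-2-enoyl chloride (senecioyl chloride) | CC(C)=CC(=O)Cl | starting material
4 | (1S,6R)-6-hydroxy-5-methylcyclohexa-2,4-dien-1-yl 3-methylbut-2-enoate | CC(C)=CC(=O)O[C@H]1C=CC=C(C)[C@H]1O | intermediate
5 | (1S,6R)-6-[(tert-butyldimethylsilyl)oxy]-5-methylcyclohexa-2,4-dien-1-yl 3-methylbut-2-enoate | CC(C)=CC(=O)O[C@H]1C=CC=C(C)[C@H]1O[Si](C)(C)C(C)(C)C | intermediate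
6 | allylmagnesium bromide | C=CC[Mg]Br | starting material
7 | 2-bromoacrolein (2-bromoprop-2-enal) | C=C(Br)C=O | starting material
8 | B-allyldiisopinocampheylborane from (+)-α-pinene (not isolated) | C=CCB([C@@H]1C[C@@H]2C[C@H]([C@H]1C)C2(C)C)[C@@H]1C[C@@H]2C[C@H]([C@H]1C)C2(C)C | intermediate
9 | (S)-2-bromohexa-1,5-dien-3-yl diisopinocampheylborinate (not isolated) | C=C(Br)[C@H](CC=C)OB([C@@H]1C[C@@H]2C[C@H]([C@H]1C)C2(C)C)[C@@H]1C[C@@H]2C[C@H]([C@H]1C)C2(C)C | intermediate
10 | (S)-2-bromohexa-1,5-dien-3-ol | C=C(Br)[C@H](CC=C)O | intermediate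
11 | (1S,2R,6S)-2-[(tert-butyldimethylsilyl)oxy]-6-[(3S)-3-hydroxyhexa-1,5-dien-2-yl]-3-methylcyclohex-3-en-1-yl 3-methylbut-2-enoate | C=C([C@H](CC=C)O)[C@@H]1CC=C(C)[C@@H](O[Si](C)(C)C(C)(C)C)[C@H]1OC(=O)C=C(C)C | intermediate
12 | angelic acid, (Z)-2-methylbut-2-enoic acid | C/C=C(/C)C(=O)O | starting material
13 | (Z)-2-methylbut-2-enoic 2,4,6-trichlorobenzoic anhydride (not isolated) | O=C(OC(=O)/C(C)=C\C)c1c(Cl)cc(Cl)cc1Cl | intermediate
14 | (1S,2R,6S)-2-[(tert-butyldimethylsilyl)oxy]-3-methyl-6-[(3S)-3-{[(Z)-2-methylbut-2-enoyl]oxy}hexa-1,5-dien-2-yl]cyclohex-3-en-1-yl 3-methylbut-2-enoate | C=C([C@H](CC=C)OC(=O)/C(C)=C\C)[C@@H]1CC=C(C)[C@@H](O[Si](C)(C)C(C)(C)C)[C@H]1OC(=O)C=C(C)C | intermediate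
15 | (1S,2S,3S,4S,6S)-2-[(tert-butyldimethylsilyl)oxy]-1-methyl-4-[(3S)-3-{[(Z)-2-methylbut-2-enoyl]oxy}hexa-1,5-dien-2-yl]-7-oxabicyclo[4.1.0]heptan-3-yl 3-methylbut-2-enoate (oxirane cis to the side chain, trans to both ring oxygens) | C=C([C@H](CC=C)OC(=O)/C(C)=C\C)[C@@H]1C[C@@H]2O[C@]2(C)[C@@H](O[Si](C)(C)C(C)(C)C)[C@H]1OC(=O)C=C(C)C | intermediate
16 | 2-methylbut-2-ene | CC=C(C)C | starting material
17 | (1S,2S,3S,4S,6S)-2-[(tert-butyldimethylsilyl)oxy]-1-methyl-4-[(3S)-6-methyl-3-{[(Z)-2-methylbut-2-enoyl]oxy}hepta-1,5-dien-2-yl]-7-oxabicyclo[4.1.0]heptan-3-yl 3-methylbut-2-enoate | C=C([C@H](CC=C(C)C)OC(=O)/C(C)=C\C)[C@@H]1C[C@@H]2O[C@]2(C)[C@@H](O[Si](C)(C)C(C)(C)C)[C@H]1OC(=O)C=C(C)C | intermediate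
18 | (1R,2S,3S,4S,6S)-2-hydroxy-1-methyl-4-[(3S)-6-methyl-3-{[(Z)-2-methylbut-2-enoyl]oxy}hepta-1,5-dien-2-yl]-7-oxabicyclo[4.1.0]heptan-3-yl 3-methylbut-2-enoate | C=C([C@H](CC=C(C)C)OC(=O)/C(C)=C\C)[C@@H]1C[C@@H]2O[C@]2(C)[C@@H](O)[C@H]1OC(=O)C=C(C)C | intermediate
19 | (1S,3S,4S,6S)-1-methyl-4-[(3S)-6-methyl-3-{[(Z)-2-methylbut-2-enoyl]oxy}hepta-1,5-dien-2-yl]-2-oxo-7-oxabicyclo[4.1.0]heptan-3-yl 3-methylbut-2-enoate (CNP0333561.1) | C=C([C@H](CC=C(C)C)OC(=O)/C(C)=C\C)[C@@H]1C[C@@H]2O[C@]2(C)C(=O)[C@H]1OC(=O)C=C(C)C | target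

## Step count and risk

Total step count: 10. Longest linear sequence: 9 steps (steps 1, 2, 3, 5, 6, 7, 8, 9, 10); step 4 prepares the side-chain fragment.

Three steps most likely to fail:

**Step 5 (intermolecular alkenyl-radical addition).** The risks are premature reduction of the alkenyl radical, telomerisation of the diene, and H delivery to C2 instead of C4. The fallback sets out from 5 and comes back at 11, inverting the polarity of the same C5–C7 bond so that the radical sits on the ring. Hydroboration of 5 with 9-BBN (THF, 0 °C) puts boron on the unsubstituted diene terminus, anti to the oxygens; NaBO3·4H2O oxidation gives the C5 alcohol (1S,2R,6R)-2-[(tert-butyldimethylsilyl)oxy]-6-hydroxy-3-methylcyclohex-3-en-1-yl 3-methylbut-2-enoate F1. Appel iodination (I2, PPh3, imidazole, PhMe) gives the C5 iodide (1R,2R,6S)-2-[(tert-butyldimethylsilyl)oxy]-6-iodo-3-methylcyclohex-3-en-1-yl 3-methylbut-2-enoate F2. Cross-electrophile coupling of F2 with bromide 10 (NiBr2(dme), 4,4'-di-tert-butyl-2,2'-bipyridine, Zn, NaI, DMA, rt) generates the secondary C5 radical, which the alkenylnickel species captures on the face trans to the C6 senecioate, giving 11.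

**Step 2 (regioselective mono-senecioylation of a cis-diol).** The risks are acylation of the proximal hydroxyl, bis-acylation and acyl migration. The fallback sets out from 2 and comes back at 4, using tin-templated differentiation instead of relying on sterics. Bu2SnO (MeOH, reflux, then evaporation) gives the dibutylstannylene acetal (3aR,7aS)-2,2-dibutyl-4-methyl-3a,7a-dihydro-1,3,2-benzodioxastannole F3. Treatment with 3 (CH2Cl2, 0 °C) acylates the activated pseudo-equatorial oxygen remote from the methyl group to give 4.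

**Step 7 (chemo- and face-selective peracid epoxidation).** The fallback sets out from 14 and comes back at 19, replacing steric control by hydroxyl direction:
- Bu4NF/AcOH desilylation of 14 gives the allylic alcohol F4.
- MnO2 (CH2Cl2) oxidises it to the enone F5.
- NaBH4/CeCl3·7H2O (MeOH, −78 °C) reduces F5 by axial hydride delivery to the C1-epimeric allylic alcohol F6, whose hydroxyl is on the upper face, trans to the C6 senecioate.
- VO(acac)2/t-BuOOH (PhH, rt) epoxidises only the ring alkene, syn to that hydroxyl, to give the epoxy alcohol F7.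
- Cross-metathesis of F7 with 16 (second-generation Grubbs catalyst RuCl2(=CHPh)(H2IMes)(PCy3)) gives the prenyl epoxy alcohol F8, the C2 epimer of 18.
- Dess–Martin oxidation of F8 gives 19.

Further compounds

F1 | step 5 | (1S,2R,6R)-2-[(tert-butyldimethylsilyl)oxy]-6-hydroxy-3-methylcyclohex-3-en-1-yl 3-methylbut-2-enoate | O[C@@H]1CC=C(C)[C@@H](O[Si](C)(C)C(C)(C)C)[C@H]1OC(=O)C=C(C)C
F2 | step 5 | (1R,2R,6S)-2-[(tert-butyldimethylsilyl)oxy]-6-iodo-3-methylcyclohex-3-en-1-yl 3-methylbut-2-enoate | I[C@H]1CC=C(C)[C@@H](O[Si](C)(C)C(C)(C)C)[C@H]1OC(=O)C=C(C)C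
F3 | step 2 | (3aR,7aS)-2,2-dibutyl-4-methyl-3a,7a-dihydro-1,3,2-benzodioxastannole (dibutylstannylene acetal of 2) | CCCC[Sn]1(CCCC)O[C@H]2C=CC=C(C)[C@H]2O1
F4 | step 7 | (1S,2R,6S)-2-hydroxy-3-methyl-6-[(3S)-3-{[(Z)-2-methylbut-2-enoyl]oxy}hexa-1,5-dien-2-yl]cyclohex-3-en-1-yl 3-methylbut-2-enoate | C=C([C@H](CC=C)OC(=O)/C(C)=C\C)[C@@H]1CC=C(C)[C@@H](O)[C@H]1OC(=O)C=C(C)C
F5 | step 7 | (1S,6S)-3-methyl-6-[(3S)-3-{[(Z)-2-methylbut-2-enoyl]oxy}hexa-1,5-dien-2-yl]-2-oxocyclohex-3-en-1-yl 3-methylbut-2-enoate | C=C([C@H](CC=C)OC(=O)/C(C)=C\C)[C@@H]1CC=C(C)C(=O)[C@H]1OC(=O)C=C(C)C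
F6 | step 7 | (1S,2S,6S)-2-hydroxy-3-methyl-6-[(3S)-3-{[(Z)-2-methylbut-2-enoyl]oxy}hexa-1,5-dien-2-yl]cyclohex-3-en-1-yl 3-methylbut-2-enoate | C=C([C@H](CC=C)OC(=O)/C(C)=C\C)[C@@H]1CC=C(C)[C@H](O)[C@H]1OC(=O)C=C(C)C
F7 | step 7 | (1R,2R,3S,4S,6S)-2-hydroxy-1-methyl-4-[(3S)-3-{[(Z)-2-methylbut-2-enoyl]oxy}hexa-1,5-dien-2-yl]-7-oxabicyclo[4.1.0]heptan-3-yl 3-methylbut-2-enoate | C=C([C@H](CC=C)OC(=O)/C(C)=C\C)[C@@H]1C[C@@H]2O[C@]2(C)[C@H](O)[C@H]1OC(=O)C=C(C)C
F8 | step 7 | (1R,2R,3S,4S,6S)-2-hydroxy-1-methyl-4-[(3S)-6-methyl-3-{[(Z)-2-methylbut-2-enoyl]oxy}hepta-1,5-dien-2-yl]-7-oxabicyclo[4.1.0]heptan-3-yl 3-methylbut-2-enoate | C=C([C@H](CC=C(C)C)OC(=O)/C(C)=C\C)[C@@H]1C[C@@H]2O[C@]2(C)[C@H](O)[C@H]1OC(=O)C=C(C)C
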